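The pitfall with a nucleophile that also couples with itself is to read its 1.00 equiv as that much electrophile turned over, and then to pay for an excess nobody has reckoned.

    electrophile + nucleophile ⇌ acid + target + leaving group (K1 = 1.54 × 10⁻⁸ M, k1 = 31.0 /M/s)
    protonated nucleophile ⇌ nucleophile + acid, settled at all times (K2 = 4.0 × 10⁻¹⁰ M)
    buffer acid ⇌ buffer base + acid, settled at all times (K3 = 1.0 × 10⁻⁹ M)
    2 nucleophile → homo dimer (k4 = 2.73 /M/s)

electrophile 34 mM; nucleophile 1.00 equiv; buffer base 2.00 equiv; buffer acid 0.300 equiv (fed, over 6.0 s); time 6.0 s

- part of the electrophile that has reacted at 6.0 s
- pH of the solution at 6.0 s

- acid is the free proton; pH is minus the decimal logarithm of its molar concentration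
- two of one species on the left: rate k times its square, two consumed each time
- run time (flask): 6.0 s

Before the next run I must decide whether this flask needs more than 1.00 equiv of nucleophile to pay for the homo dimer. Electrophile (E) and nucleophile (N) are charged equally, so both are limiting reagents, and I write the balance of N: charged equals free, plus protonated, plus turned over by the forward step, plus two for each homo dimer. The two ways of spending N go at the forward rate and at 2 times the dimerisation rate. Their quotient is the forward constant times [E] over 2 times the dimerisation constant times [N], and with equal charges it starts at 5.68. That is the selectivity factor S, nucleophile sent forward per nucleophile lost to homo dimer.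

Each forward turn takes one E and one N, while dimerisation and protonation take N alone, so I expect [E]/[N] to climb and S with it. I therefore take the starting value as a floor on S, and then the homo dimer takes at most 15.0 % of what the forward step and dimerisation spend between them, the way back not counted. One division gives me that bound on the share, though it gives no conversion. Against that share I charge no excess to pay for the homo dimer and keep 1.00 equiv.

The forecast steps by hand and commits to actual values, 68.7 % reacted and pH 9.23, noting “Dimerisation consumes about 2.9 mM of nucleophile, mostly early”.

The simulation gives 69.4 % reacted at pH 9.22. At 6.00 s the forward step, counted without its way back, uses nucleophile 20 times as fast as dimerisation, well above the starting S of 5.68. The neighbour flask with 0.400 equiv of nucleophile starts at S = 14.2, which gives its homo dimer a share of at most 6.58 % by the same division. That neighbour flask reaches 36.1 %, and at 6.00 s its homo dimer holds 3.55 % of the nucleophile found in target and homo dimer together.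

The numbers of this flask belong to no real substance; the result is computed.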